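**Plan**

- Retrosynthesis: ring C is opened at O1–C2 and C4–C4a (flavanone numbering, ring B primed). Ring A is then taken back one oxidation level to a 2‑prenylcyclohexane‑1,3‑dione.
- Feature used: ring A carries its oxygens on C7 and C8a in a 1,3‑relationship, with the prenylated C8 between them and the acyl‑bearing C4a next to C8a. This is a C‑alkylated cyclohexane‑1,3‑dione whose α'‑carbon (C4a) is an enolate carbon and whose carbonyl oxygen (O1) becomes an enol oxygen once C4a is acylated.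
- Forward: ring B is elaborated to a prenylated cinnamoyl chloride, and ring A is carried as a carbocyclic silyl vinylogous ester. One operation joins them by Claisen C‑acylation (C4–C4a) and 6‑endo oxa‑Michael closure (O1–C2), which creates ring C.
- Ring A is aromatised last by quinone dehydrogenation, then both silyl groups are removed.
- Stereochemistry: C2 (S) is set in the ring closure by a bifunctional cinchona thiourea. Both prenyl groups are placed on simple precursors (dione C2, phenol ortho carbon), so no late prenylation is needed.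

Key step: step 7

Remark: the face selectivity of the cinchona catalyst in step 7 cannot be derived safely from a model; the quinidine‑derived thiourea is written, and its quinine‑derived pseudo‑enantiomer takes its place if a trial closure shows the opposite sense.

**Route**

Step 1
Reactants: 1 cyclohexane‑1,3‑dione; 2 prenyl bromide (1‑bromo‑3‑methylbut‑2‑ene)
Product: 3 2‑(3‑methylbut‑2‑en‑1‑yl)cyclohexane‑1,3‑dione
Conditions: KOH (1.0 equiv), H2O, 0 °C → rt
Reagents that add atoms: none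
Why: C‑alkylation of the dione enolate by the allylic bromide in water, where hydrogen bonding to the enolate oxygen favours C‑ over O‑attack; this fixes the prenyl group on the carbon that becomes C8, between the two oxygens.

Step 2
Reactants: 3 2‑(3‑methylbut‑2‑en‑1‑yl)cyclohexane‑1,3‑dione
Product: 4 2‑(3‑methylbut‑2‑en‑1‑yl)‑3‑[(triisopropylsilyl)oxy]cyclohex‑2‑en‑1‑one
Conditions: i‑Pr3SiCl, Et3N, DMAP (cat.), CH2Cl2, 0 °C → rt
Reagents that add atoms: triisopropylsilyl chloride, CC(C)[Si](Cl)(C(C)C)C(C)C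
Why: O‑silylation of the enolised 1,3‑dione by the hard silyl chloride should give the silyl vinylogous ester (a Stork–Danheiser‑type substrate) under base‑only conditions that avoid acid‑induced cyclisation of the enol onto the prenyl group; the bulky silyl group later becomes the C7 aryl silyl ether.

Step 3
Reactants: 5 4‑hydroxybenzaldehyde; 2 prenyl bromide
Product: 6 4‑hydroxy‑3‑(3‑methylbut‑2‑en‑1‑yl)benzaldehyde
Conditions: KOH (1.1 equiv), H2O, rt
Reagents that add atoms: none
Why: ortho C‑alkylation of the phenoxide by the allylic bromide in water (phenoxide C‑allylation under hydrogen‑bonding solvation of oxygen); the para position is blocked by the formyl group, so only the ortho carbon (future C3') can react.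

Step 4
Reactants: 6 4‑hydroxy‑3‑(3‑methylbut‑2‑en‑1‑yl)benzaldehyde; 7 malonic acid
Product: 8 (2E)‑3‑[4‑hydroxy‑3‑(3‑methylbut‑2‑en‑1‑yl)phenyl]prop‑2‑enoic acid
Conditions: pyridine, piperidine (cat.), 90 °C
Reagents that add atoms: none
Why: Doebner modification of the Knoevenagel condensation: condensation with malonic acid followed by decarboxylation should give the (E)‑cinnamic acid, and the basic medium leaves the ortho‑prenyl phenol untouched.

Step 5
Reactants: 8 (2E)‑3‑[4‑hydroxy‑3‑(3‑methylbut‑2‑en‑1‑yl)phenyl]prop‑2‑enoic acid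
Product: 9 tert‑butyldimethylsilyl (2E)‑3‑{4‑[(tert‑butyldimethylsilyl)oxy]‑3‑(3‑methylbut‑2‑en‑1‑yl)phenyl}prop‑2‑enoate
Conditions: t‑BuMe2SiCl (2.3 equiv), imidazole, DMF, rt
Reagents that add atoms: tert‑butyldimethylsilyl chloride, CC(C)(C)[Si](C)(C)Cl
Why: silylation of both the phenol and the carboxylic acid (silyl ether and silyl ester formation) protects O4' for the enolate chemistry and prepares the acid for activation under neutral conditions.

Step 6
Reactants: 9 tert‑butyldimethylsilyl (2E)‑3‑{4‑[(tert‑butyldimethylsilyl)oxy]‑3‑(3‑methylbut‑2‑en‑1‑yl)phenyl}prop‑2‑enoate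
Product: 10 (2E)‑3‑{4‑[(tert‑butyldimethylsilyl)oxy]‑3‑(3‑methylbut‑2‑en‑1‑yl)phenyl}prop‑2‑enoyl chloride
Conditions: (COCl)2 (1.2 equiv), DMF (cat.), CH2Cl2, 0 °C → rt; volatiles removed in vacuo, used crude
Reagents that add atoms: oxalyl chloride, O=C(Cl)C(=O)Cl
Why: the chloroiminium salt from oxalyl chloride and DMF (Vilsmeier‑type activation) converts the silyl ester directly into the acid chloride with loss of the silyl chloride, so no HCl is formed that could add to the prenyl group, and the aryl silyl ether does not react.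

Step 7
Reactants: 4 2‑(3‑methylbut‑2‑en‑1‑yl)‑3‑[(triisopropylsilyl)oxy]cyclohex‑2‑en‑1‑one (2.0 equiv); 10 (2E)‑3‑{4‑[(tert‑butyldimethylsilyl)oxy]‑3‑(3‑methylbut‑2‑en‑1‑yl)phenyl}prop‑2‑enoyl chloride (1.0 equiv)
Product: 13 (2S)‑2‑{4‑[(tert‑butyldimethylsilyl)oxy]‑3‑(3‑methylbut‑2‑en‑1‑yl)phenyl}‑8‑(3‑methylbut‑2‑en‑1‑yl)‑7‑[(triisopropylsilyl)oxy]‑2,3,5,6‑tetrahydro‑4H‑chromen‑4‑one, via lithium dienolate 11 (not isolated), via enol diketone 12 (not isolated)
Conditions: LiN(i‑Pr)2 (2.0 equiv), THF, −78 °C; 10, −78 → −40 °C; AcOH (2.0 equiv), cold pH 7 buffer wash, solvent exchange to toluene (crude 12 not purified); 9‑amino(9‑deoxy)epi‑quinidine 3,5‑bis(trifluoromethyl)phenyl thiourea (10 mol%), −20 °C → rt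
Reagents that add atoms: none
Why: Proposed new method: kinetic deprotonation of vinylogous ester 4 at its α'‑CH2 (the future C4a) gives the cross‑conjugated dienolate 11, which is C‑acylated by 10 in a Claisen‑type acylation (C4–C4a), the second equivalent of 11 storing the product as its lithium diketonate until the acetic acid quench releases the chelated enol 12, the non‑aromatic counterpart of a 2'‑hydroxychalcone. The bifunctional catalyst then deprotonates the acidic enol O–H with its quinuclidine nitrogen, binds the C4 carbonyl oxygen with the thiourea N–H pair, and the enol oxygen adds to the cinnamoyl β‑carbon in a 6‑endo‑trig oxa‑Michael closure (O1–C2, formally the oxa‑6π closure of the O1=C8a–C4a=C4–C3=C2 oxatriene) while the ammonium ion returns the proton to C3. The closest known reaction type is the cinchona‑thiourea‑catalysed enantioselective oxa‑Michael cyclisation of 2'‑hydroxychalcone‑type substrates to flavanones; new here are the enolised β‑diketone of a dearomatised ring A as the oxygen nucleophile and the unactivated cinnamoyl acceptor. C2 is the only new stereocentre and is set under catalyst control, the chiral ion pair exposing one face of the s‑trans enone to O1. The step needs C‑ over O‑acylation and 1,2‑ over 1,4‑attack (lithium enolate, acid chloride, THF, −78 °C) and closure through O1 alone, which the substrate secures because the prenylated C8 has no hydrogen, the γ‑CH2 is not deprotonated under kinetic conditions and O1 is the only enol oxygen six atoms away from C2. The C3–H of the vinylogous ester product 13 is too weakly acidic for the amine to reopen the ring, so the new stereocentre should persist.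

Step 8
Reactants: 13 (2S)‑2‑{4‑[(tert‑butyldimethylsilyl)oxy]‑3‑(3‑methylbut‑2‑en‑1‑yl)phenyl}‑8‑(3‑methylbut‑2‑en‑1‑yl)‑7‑[(triisopropylsilyl)oxy]‑2,3,5,6‑tetrahydro‑4H‑chromen‑4‑one
Product: 14 (2S)‑2‑{4‑[(tert‑butyldimethylsilyl)oxy]‑3‑(3‑methylbut‑2‑en‑1‑yl)phenyl}‑8‑(3‑methylbut‑2‑en‑1‑yl)‑7‑[(triisopropylsilyl)oxy]‑2,3‑dihydro‑4H‑chromen‑4‑one
Conditions: DDQ (1.05 equiv), toluene, 0 °C → rt
Reagents that add atoms: none
Why: quinone dehydrogenation: DDQ should take a hydride from C5 to give a cation stabilised by O1 and the C7 silyloxy group, and loss of the C6 proton aromatises ring A, which should be far faster at 0 °C than attack at the prenyl CH2 groups or at C2–C3; C2 is not involved and keeps its configuration.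

Step 9
Reactants: 14 (2S)‑2‑{4‑[(tert‑butyldimethylsilyl)oxy]‑3‑(3‑methylbut‑2‑en‑1‑yl)phenyl}‑8‑(3‑methylbut‑2‑en‑1‑yl)‑7‑[(triisopropylsilyl)oxy]‑2,3‑dihydro‑4H‑chromen‑4‑one
Product: 15 glabrol, (2S)‑7‑hydroxy‑2‑[4‑hydroxy‑3‑(3‑methylbut‑2‑en‑1‑yl)phenyl]‑8‑(3‑methylbut‑2‑en‑1‑yl)‑2,3‑dihydro‑4H‑chromen‑4‑one
Conditions: Bu4NF (2.5 equiv), AcOH (2.5 equiv), THF, 0 °C
Reagents that add atoms: none
Why: fluoride‑mediated cleavage of both aryl silyl ethers (desilylation); acetic acid buffers the phenoxides so that base‑induced opening of the flavanone (retro‑oxa‑Michael) and hence racemisation at C2 should be avoided.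

**Compound list**

1 | cyclohexane‑1,3‑dione | O=C1CCCC(=O)C1 | starting material
2 | prenyl bromide (1‑bromo‑3‑methylbut‑2‑ene) | CC(C)=CCBr | starting material
3 | 2‑(3‑methylbut‑2‑en‑1‑yl)cyclohexane‑1,3‑dione | CC(C)=CCC1C(=O)CCCC1=O | intermediate
4 | 2‑(3‑methylbut‑2‑en‑1‑yl)‑3‑[(triisopropylsilyl)oxy]cyclohex‑2‑en‑1‑one | CC(C)=CCC1=C(O[Si](C(C)C)(C(C)C)C(C)C)CCCC1=O | intermediate
5 | 4‑hydroxybenzaldehyde | O=Cc1ccc(O)cc1 | starting material
6 | 4‑hydroxy‑3‑(3‑methylbut‑2‑en‑1‑yl)benzaldehyde | CC(C)=CCc1cc(C=O)ccc1O | intermediate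
7 | malonic acid | OC(=O)CC(=O)O | starting material
8 | (2E)‑3‑[4‑hydroxy‑3‑(3‑methylbut‑2‑en‑1‑yl)phenyl]prop‑2‑enoic acid | CC(C)=CCc1cc(/C=C/C(=O)O)ccc1O | intermediate
9 | tert‑butyldimethylsilyl (2E)‑3‑{4‑[(tert‑butyldimethylsilyl)oxy]‑3‑(3‑methylbut‑2‑en‑1‑yl)phenyl}prop‑2‑enoate | CC(C)=CCc1cc(/C=C/C(=O)O[Si](C)(C)C(C)(C)C)ccc1O[Si](C)(C)C(C)(C)C | intermediate
10 | (2E)‑3‑{4‑[(tert‑butyldimethylsilyl)oxy]‑3‑(3‑methylbut‑2‑en‑1‑yl)phenyl}prop‑2‑enoyl chloride | CC(C)=CCc1cc(/C=C/C(=O)Cl)ccc1O[Si](C)(C)C(C)(C)C | intermediate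
11 | lithium dienolate of 4 (lithium 2‑(3‑methylbut‑2‑en‑1‑yl)‑3‑[(triisopropylsilyl)oxy]cyclohexa‑1,5‑dien‑1‑olate) | CC(C)=CCC1=C(O[Si](C(C)C)(C(C)C)C(C)C)CCC=C1[O-].[Li+] | intermediate
12 | enol diketone, (2E)‑3‑{4‑[(tert‑butyldimethylsilyl)oxy]‑3‑(3‑methylbut‑2‑en‑1‑yl)phenyl}‑1‑{2‑hydroxy‑3‑(3‑methylbut‑2‑en‑1‑yl)‑4‑[(triisopropylsilyl)oxy]cyclohexa‑1,3‑dien‑1‑yl}prop‑2‑en‑1‑one | CC(C)=CCC1=C(O[Si](C(C)C)(C(C)C)C(C)C)CCC(C(=O)/C=C/c2ccc(O[Si](C)(C)C(C)(C)C)c(CC=C(C)C)c2)=C1O | intermediate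
13 | (2S)‑2‑{4‑[(tert‑butyldimethylsilyl)oxy]‑3‑(3‑methylbut‑2‑en‑1‑yl)phenyl}‑8‑(3‑methylbut‑2‑en‑1‑yl)‑7‑[(triisopropylsilyl)oxy]‑2,3,5,6‑tetrahydro‑4H‑chromen‑4‑one | CC(C)=CCC1=C(O[Si](C(C)C)(C(C)C)C(C)C)CCC2=C1O[C@H](c1ccc(O[Si](C)(C)C(C)(C)C)c(CC=C(C)C)c1)CC2=O | intermediate
14 | (2S)‑2‑{4‑[(tert‑butyldimethylsilyl)oxy]‑3‑(3‑methylbut‑2‑en‑1‑yl)phenyl}‑8‑(3‑methylbut‑2‑en‑1‑yl)‑7‑[(triisopropylsilyl)oxy]‑2,3‑dihydro‑4H‑chromen‑4‑one | CC(C)=CCc1c(O[Si](C(C)C)(C(C)C)C(C)C)ccc2c1O[C@H](c1ccc(O[Si](C)(C)C(C)(C)C)c(CC=C(C)C)c1)CC2=O | intermediate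
15 | glabrol, (2S)‑7‑hydroxy‑2‑[4‑hydroxy‑3‑(3‑methylbut‑2‑en‑1‑yl)phenyl]‑8‑(3‑methylbut‑2‑en‑1‑yl)‑2,3‑dihydro‑4H‑chromen‑4‑one | CC(C)=CCc1c(O)ccc2c1O[C@H](c1ccc(O)c(CC=C(C)C)c1)CC2=O | target

**Step count and risks**

Total steps: 9. Longest linear sequence: 7 steps (steps 3 to 9, from 5).

Steps most likely to fail:

1. Step 7 (proposed new method). The closure may be slow and poorly face‑selective, because the enol oxygen is tied up in its O–H···O=C chelate and the acceptor is an unactivated, electron‑rich cinnamoyl group; O‑acylation of 11 may also compete with C‑acylation. Fallback with known chemistry, setting out from 12 (made as in step 7) and returning at 14: the closure is run with an achiral amine (quinuclidine, toluene) to give the racemic tetrahydrochromenone F1, which is dehydrogenated under the conditions of step 8 to the racemic bis‑silyl flavanone F2. Kinetic resolution by asymmetric transfer hydrogenation (RuCl(p‑cymene)[TsDPEN], HCO2H/Et3N, the enantiomer of the diamine chosen so that the (2R)‑ketone is the one reduced) should convert the unwanted enantiomer into the cis‑configured (2R,4R)‑flavan‑4‑ol F3 and leave 14, separated by chromatography.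

2. Step 8. Hydride abstraction by the quinone may also take place at the doubly activated CH2 groups of the prenyl side chains or continue at C2–C3 to the flavone, and the silyl dienol ether may be lost before aromatisation. Fallback, setting out from the lithium salt of 12 (step 7 before the acetic acid quench) and returning at 14: ring A is brought to the aromatic level before ring C exists, without a quinone. The diketonate is selenenylated at C4a (PhSeCl, THF, −78 °C) to the selenide F4. Oxidation (H2O2, pyridine, CH2Cl2, 0 °C), selenoxide syn‑elimination towards C5 and tautomerisation should give the 2'‑hydroxychalcone F5. Its amine‑catalysed oxa‑Michael closure (the classical chalcone–flavanone isomerisation) gives the racemic bis‑silyl flavanone F2, which is resolved as described under 1 to give 14.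

3. Step 3. O‑alkylation and double alkylation of the ambident phenoxide may outrun ortho C‑alkylation, and conversion in water may stay low. Fallback, setting out from 5 and returning at 6: Pd(PPh3)4‑catalysed O‑allylation of 5 with methyl 2‑methylbut‑3‑en‑2‑yl carbonate (THF, 0 °C) should give the tertiary allyl ether 4‑[(2‑methylbut‑3‑en‑2‑yl)oxy]benzaldehyde F6, whose aromatic Claisen rearrangement (N,N‑diethylaniline, heat) delivers the prenyl group to the ortho carbon and gives 6.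

**Further compounds**

F1 | step 7 | racemic 2‑{4‑[(tert‑butyldimethylsilyl)oxy]‑3‑(3‑methylbut‑2‑en‑1‑yl)phenyl}‑8‑(3‑methylbut‑2‑en‑1‑yl)‑7‑[(triisopropylsilyl)oxy]‑2,3,5,6‑tetrahydro‑4H‑chromen‑4‑one | CC(C)=CCC1=C(O[Si](C(C)C)(C(C)C)C(C)C)CCC2=C1OC(c1ccc(O[Si](C)(C)C(C)(C)C)c(CC=C(C)C)c1)CC2=O
F2 | step 7 | racemic 2‑{4‑[(tert‑butyldimethylsilyl)oxy]‑3‑(3‑methylbut‑2‑en‑1‑yl)phenyl}‑8‑(3‑methylbut‑2‑en‑1‑yl)‑7‑[(triisopropylsilyl)oxy]‑2,3‑dihydro‑4H‑chromen‑4‑one | CC(C)=CCc1c(O[Si](C(C)C)(C(C)C)C(C)C)ccc2c1OC(c1ccc(O[Si](C)(C)C(C)(C)C)c(CC=C(C)C)c1)CC2=O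
F3 | step 7 | (2R,4R)‑2‑{4‑[(tert‑butyldimethylsilyl)oxy]‑3‑(3‑methylbut‑2‑en‑1‑yl)phenyl}‑8‑(3‑methylbut‑2‑en‑1‑yl)‑7‑[(triisopropylsilyl)oxy]‑3,4‑dihydro‑2H‑chromen‑4‑ol | CC(C)=CCc1c(O[Si](C(C)C)(C(C)C)C(C)C)ccc2c1O[C@@H](c1ccc(O[Si](C)(C)C(C)(C)C)c(CC=C(C)C)c1)C[C@H]2O
F4 | step 8 | 6‑[(2E)‑3‑{4‑[(tert‑butyldimethylsilyl)oxy]‑3‑(3‑methylbut‑2‑en‑1‑yl)phenyl}prop‑2‑enoyl]‑2‑(3‑methylbut‑2‑en‑1‑yl)‑6‑(phenylselanyl)‑3‑[(triisopropylsilyl)oxy]cyclohex‑2‑en‑1‑one | CC(C)=CCC1=C(O[Si](C(C)C)(C(C)C)C(C)C)CCC([Se]c2ccccc2)(C(=O)/C=C/c2ccc(O[Si](C)(C)C(C)(C)C)c(CC=C(C)C)c2)C1=O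
F5 | step 8 | (2E)‑3‑{4‑[(tert‑butyldimethylsilyl)oxy]‑3‑(3‑methylbut‑2‑en‑1‑yl)phenyl}‑1‑{2‑hydroxy‑3‑(3‑methylbut‑2‑en‑1‑yl)‑4‑[(triisopropylsilyl)oxy]phenyl}prop‑2‑en‑1‑one | CC(C)=CCc1c(O[Si](C(C)C)(C(C)C)C(C)C)ccc(C(=O)/C=C/c2ccc(O[Si](C)(C)C(C)(C)C)c(CC=C(C)C)c2)c1O
F6 | step 3 | 4‑[(2‑methylbut‑3‑en‑2‑yl)oxy]benzaldehyde | C=CC(C)(C)Oc1ccc(C=O)cc1
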